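The product to watch is D.L free in solution, which can pass into E or into crystals of X.

    D + L → D.L (k1 = 0.066 L mol⁻¹ s⁻¹)
    X ⇌ D.L, rate k2*(cs2 - [D.L]) while solid is left; crystals form when [D.L] > cs2 (cs2 = 0.11 M, k2 = 0.17 s⁻¹)
    Q ⇌ D, rate k3*(cs3 - [D]) while solid is left; crystals form when [D] > cs3 (cs3 = 0.11 M, k3 = 0.050 s⁻¹)
    D.L ⇌ E (K4 = 0.38, k4 = 0.014 s⁻¹)

| flask | Q | L | time |
|---|---|---|---|
| gamma | 0.040 M | 0.210 M | 15 min |
| theta | 0.080 M | 0.210 M | 15 min |
| alpha | 0.15 M | 0.210 M | 15 min |
| eta | 0.30 M | 0.210 M | 15 min |

- amounts and yields of D.L count X too
- given per volume of solution although it is solid: Q, X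
- at the start none of Q is in solution
- the concentration of D.L that is asked is that of its free form alone
- "hardly changes" means that all values lie within two and a half points (for a concentration: within two and a half percent of the largest)
- run time (gamma): 15 min

* [D.L] (only what is free in solution) at the end for gamma, theta, alpha, eta, in this order
* how the row runs (falls, then rises / hardly changes / rises, then falls / falls all the way / rises all the way)

Turn the time first. By hand, in gamma, D has a half-life of 0.83 min at L as charged, and dissolved D.L and E relax, both ways together, with a half-life of 0.227 min. Both are shorter than the 15 min run, so I expect a longer gamma run to add little.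

Turn the charge of Q next. With no X present and E at equilibrium with D.L, E over free D.L equals 0.38, so the free share of the product is

free share = 1 / (1 + K4) = 72.5%

The ceiling charge is the amount of product, per volume, at which free D.L just reaches its solubility:

ceiling charge = solubility of D.L × (1 + K4) = 0.152 M

With conversion complete and less product than this, free D.L follows the charge, order one in Q. With more product than this, crystals form and free D.L stays at solubility, order zero. Gamma, theta and alpha are charged below the ceiling, so my reckoning, which takes conversion as complete, gives

free D.L = charge of Q × free share = 0.0290 M, 0.0580 M, 0.109 M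

Turn L last. In eta, L is the limiting reagent, since its charge of 0.210 M is less than the 0.30 M of Q. That charge still exceeds the ceiling, so I put eta at the solubility, 0.11 M, a small step above alpha.

The forecast gives 0.029 M, 0.058 M, 0.1077 M and 0.11 M, and says the row rises all the way. Its alpha value is lower than my 0.109 M, and it calls that flask “slightly short of complete conversion”.

The flasks end at 0.0290 M, 0.0580 M, 0.108 M and 0.110 M, so the row rises all the way. The local order in Q, percent change of free D.L per percent of Q, is 1.0 in gamma and −0.0015 in eta. In eta, the L charge less the ceiling charge leaves 0.0582 M, which is 19.4% of the Q charged, and X stands at 19.1% after 15.0 min.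

(All constants were chosen freely, and the outcome is calculated.)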